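**Plan**
Retrosynthesis: remove the two silyl ethers; open ring C (the pyran ring) at C2-C3 together with one benzylic C-H of the C3 benzyl group (reductive Prins cyclisation); cut the acetal bond O1-C2 to give 2,4-dimethoxybenzaldehyde and an achiral phenol; cut both C4-alkenyl bonds back to a Boc-protected salicylaldehyde and two equivalents of one alkenyl Grignard reagent.
Enabling feature: the 4-hydroxybenzyl group on C3 is a 4-hydroxystyryl arm whose inner carbon has bonded to C2 and whose benzylic carbon has taken up hydride, and C4 carries an intact 4-hydroxystyryl arm. C4 is therefore a latent symmetric bis(styryl)methine on ring A, next to the phenol oxygen O1 that can carry C2 as an oxocarbenium ion.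
Forward: an o-quinone methide cascade on the ring A aldehyde puts both arms on C4; O1 is tied to C2 as a mixed acetal; one ionisation closes ring C through C2-C3 and hydride capture turns the reacting arm into the benzyl group; desilylation ends the route.
Stereochemistry: C2, C3 and C4 all arise in the ring closure. The all-trans relationship comes from an all-equatorial half-chair, the absolute configuration from a chiral counteranion that selects one of the two enantiotopic arms. Both E alkenes come from the Takai olefination.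

Key step: step 7

Assumption: the sense of induction of the chiral anion in step 7 cannot be predicted with confidence; the (S,S)-acid is written, and its antipode is used if it favours the (2S,3S,4S) series.

Step 1
Reactants: 1 4-hydroxybenzaldehyde
Product: 2 4-(triisopropylsilyloxy)benzaldehyde
Conditions: TIPSCl, imidazole, DMF, rt
Reagents that add atoms: triisopropylsilyl chloride CC(C)[Si](Cl)(C(C)C)C(C)C
Why: Standard imidazole-mediated silylation of a phenol, which leaves the aldehyde untouched and gives an electron-rich aryl ether that withstands organometallic reagents and Lewis acids at low temperature.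

Step 2
Reactants: 2 4-(triisopropylsilyloxy)benzaldehyde
Product: 3 (E)-[4-(2-iodoethenyl)phenoxy]triisopropylsilane
Conditions: CrCl2, CHI3, THF, 0 °C to rt
Reagents that add atoms: iodoform IC(I)I
Why: Takai olefination, in which the geminal dichromium species from CHI3 adds to the aryl aldehyde and eliminates to the E-alkenyl iodide with the high E selectivity typical of aromatic aldehydes.

Step 3
Reactants: 4 2-hydroxy-4-methoxybenzaldehyde
Product: 5 tert-butyl 2-formyl-5-methoxyphenyl carbonate
Conditions: Boc2O, i-Pr2NEt, DMAP (cat.), THF, rt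
Reagents that add atoms: di-tert-butyl dicarbonate CC(C)(C)OC(=O)OC(=O)OC(C)(C)C
Why: DMAP-catalysed O-acylation of the phenol gives the aryl carbonate that later serves as the internal trigger for o-quinone methide formation.

Step 4
Reactants: 3 (E)-[4-(2-iodoethenyl)phenoxy]triisopropylsilane (2.4 equiv), 5 tert-butyl 2-formyl-5-methoxyphenyl carbonate
Product: 8 2-{(1E,4E)-1,5-bis[4-(triisopropylsilyloxy)phenyl]penta-1,4-dien-3-yl}-5-methoxyphenol, via alkenylmagnesium chloride 6 (not isolated), via o-quinone methide 7 (not isolated)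
Conditions: i-PrMgCl·LiCl, THF, −20 °C to rt; then 5, −78 °C to rt; aq. NH4Cl
Reagents that add atoms: none
Why: Stereoretentive iodine-magnesium exchange gives 6, and the known o-quinone methide cascade of O-Boc salicylaldehydes with Grignard reagents follows (1,2-addition, Boc migration to the benzylic alkoxide, loss of tert-butyl carbonate to 7, then magnesium-directed 1,4-addition of a second equivalent of 6); the two arms are identical, so no stereocentre is formed.

Step 5
Reactants: 9 2,4-dimethoxybenzaldehyde
Product: 10 1-(dimethoxymethyl)-2,4-dimethoxybenzene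
Conditions: HC(OMe)3, p-TsOH·H2O (cat.), rt; then Et3N
Reagents that add atoms: trimethyl orthoformate COC(OC)OC
Why: Acid-catalysed acetalisation with the orthoformate as methoxy source and water scavenger, which is fast for this electron-rich aldehyde.

Step 6
Reactants: 8 2-{(1E,4E)-1,5-bis[4-(triisopropylsilyloxy)phenyl]penta-1,4-dien-3-yl}-5-methoxyphenol, 10 1-(dimethoxymethyl)-2,4-dimethoxybenzene
Product: 12 mixed O-aryl O-methyl acetal of 2,4-dimethoxybenzaldehyde with phenol 8 (racemic at the acetal carbon), via α-chloro ether 11 (not isolated)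
Conditions: 10, AcCl, CH2Cl2, 0 °C; then 8, i-Pr2NEt, CH2Cl2, −78 to 0 °C; filtration through basic alumina
Reagents that add atoms: none
Why: Acetyl chloride converts the dimethyl acetal into the α-chloro ether (as in the preparation of MOMCl from dimethoxymethane), which O-alkylates the phenol under amine base exactly as in a MOM protection, so the tether is made without free acid; the acetal stereocentre is lost on ionisation in the next step.

Step 7
Reactants: 12 mixed O-aryl O-methyl acetal
Product: 15 (2R,3R,4R)-bis(triisopropylsilyl) ether of caraganin C, via oxocarbenium ion 13 (not isolated), via benzylic cation 14 (not isolated)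
Conditions: (S,S)-IDPi acid HN[P(=NSO2CF3)(O2C20H10Ar2)]2, with O2C20H10Ar2 = (S)-3,3'-Ar2-1,1'-binaphthalene-2,2'-diolate and Ar = 3,5-(CF3)2C6H3 (5 mol %), Et3SiH (2 equiv), toluene, −60 °C
Reagents that add atoms: none
Why: Proposed new method: the acid is silylated by Et3SiH and the resulting silylium/IDPi pair removes the methoxy group of 12 (the more Lewis-basic acetal oxygen) as Et3SiOMe, giving the O-aryl oxocarbenium ion 13 paired with the chiral anion; the inner alkene carbon of one 4-silyloxystyryl arm attacks the oxocarbenium carbon (Prins cyclisation, Markovnikov, so that the charge lands on the 4-silyloxybenzylic carbon of 14) and 14 takes hydride from Et3SiH, which regenerates the silylium catalyst. The closest known reaction types are the IDPi-catalysed asymmetric Prins cyclisation of aldehydes with homoallylic alcohols, silylium/IDPi-catalysed enantioselective additions to oxocarbenium ions generated from acetals, and Lewis-acid Prins cyclisations of mixed acetals ended by silane reduction. Ring C closes in a six-membered mode that is endo for the C=O bond of the oxocarbenium ion and exo for the attacking alkene, through a half-chair with the 2,4-dimethoxyphenyl group, the developing benzylic carbon and the spectator styryl arm all pseudo-equatorial. That half-chair (E-oxocarbenium ion, substrate control) fixes the 2,3-trans and 3,4-trans relationships, so the three new stereocentres C2, C3 and C4 are set together and their absolute sense follows from a single choice, which enantiotopic arm meets which oxocarbenium face, made by the chiral anion. The step needs ring closure to outrun hydride reduction of 13 (intramolecular π-attack against bimolecular transfer from a silane of comparable nucleophilicity), irreversibility (fast hydride capture of 14 blocks retro-Prins equilibration) and no Friedel-Crafts capture of 14 (the free ortho position of the C2 aryl ring is meta to both methoxy groups); the product ether is far less easily ionised than the acetal at this temperature.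

Step 8
Reactants: 15 (2R,3R,4R)-bis(triisopropylsilyl) ether of caraganin C
Product: 16 caraganin C
Conditions: TBAF, AcOH, THF, 0 °C
Reagents that add atoms: none
Why: Buffered fluoride cleaves both aryl silyl ethers without touching the methyl ethers, the E alkene or the three stereocentres.

**Compound list**
1 | 4-hydroxybenzaldehyde | O=Cc1ccc(O)cc1 | starting material
2 | 4-(triisopropylsilyloxy)benzaldehyde | CC(C)[Si](Oc1ccc(C=O)cc1)(C(C)C)C(C)C | intermediate
3 | (E)-[4-(2-iodoethenyl)phenoxy]triisopropylsilane | CC(C)[Si](Oc1ccc(/C=C/I)cc1)(C(C)C)C(C)C | intermediate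
4 | 2-hydroxy-4-methoxybenzaldehyde | COc1ccc(C=O)c(O)c1 | starting material
5 | tert-butyl 2-formyl-5-methoxyphenyl carbonate | COc1ccc(C=O)c(OC(=O)OC(C)(C)C)c1 | intermediate
6 | (E)-{2-[4-(triisopropylsilyloxy)phenyl]ethenyl}magnesium chloride (LiCl complex) | CC(C)[Si](Oc1ccc(/C=C/[Mg]Cl)cc1)(C(C)C)C(C)C | intermediate
7 | o-quinone methide, 3-methoxy-6-{(E)-3-[4-(triisopropylsilyloxy)phenyl]prop-2-enylidene}cyclohexa-2,4-dien-1-one | COC1=CC(=O)C(=C/C=C/c2ccc(O[Si](C(C)C)(C(C)C)C(C)C)cc2)C=C1 | intermediate
8 | 2-{(1E,4E)-1,5-bis[4-(triisopropylsilyloxy)phenyl]penta-1,4-dien-3-yl}-5-methoxyphenol (achiral) | COc1ccc(C(/C=C/c2ccc(O[Si](C(C)C)(C(C)C)C(C)C)cc2)/C=C/c2ccc(O[Si](C(C)C)(C(C)C)C(C)C)cc2)c(O)c1 | intermediate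
9 | 2,4-dimethoxybenzaldehyde | COc1ccc(C=O)c(OC)c1 | starting material
10 | 1-(dimethoxymethyl)-2,4-dimethoxybenzene | COc1ccc(C(OC)OC)c(OC)c1 | intermediate
11 | 1-[chloro(methoxy)methyl]-2,4-dimethoxybenzene | COc1ccc(C(Cl)OC)c(OC)c1 | intermediate
12 | 1-[{2-[(1E,4E)-1,5-bis(4-triisopropylsilyloxyphenyl)penta-1,4-dien-3-yl]-5-methoxyphenoxy}(methoxy)methyl]-2,4-dimethoxybenzene (racemic at the acetal carbon) | COc1ccc(C(/C=C/c2ccc(O[Si](C(C)C)(C(C)C)C(C)C)cc2)/C=C/c2ccc(O[Si](C(C)C)(C(C)C)C(C)C)cc2)c(OC(OC)c2ccc(OC)cc2OC)c1 | intermediate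
13 | O-aryl oxocarbenium ion from 12 (IDPi counteranion) | COc1ccc(C(/C=C/c2ccc(O[Si](C(C)C)(C(C)C)C(C)C)cc2)/C=C/c2ccc(O[Si](C(C)C)(C(C)C)C(C)C)cc2)c([O+]=Cc2ccc(OC)cc2OC)c1 | intermediate
14 | 4-silyloxybenzylic cation on C3 of the closed all-trans chroman (IDPi counteranion) | COc1ccc2c(c1)O[C@@H](c1ccc(OC)cc1OC)[C@H]([CH+]c1ccc(O[Si](C(C)C)(C(C)C)C(C)C)cc1)[C@H]2/C=C/c1ccc(O[Si](C(C)C)(C(C)C)C(C)C)cc1 | intermediate
15 | (2R,3R,4R)-2-(2,4-dimethoxyphenyl)-7-methoxy-3-[4-(triisopropylsilyloxy)benzyl]-4-{(E)-2-[4-(triisopropylsilyloxy)phenyl]ethenyl}chroman | COc1ccc2c(c1)O[C@@H](c1ccc(OC)cc1OC)[C@H](Cc1ccc(O[Si](C(C)C)(C(C)C)C(C)C)cc1)[C@H]2/C=C/c1ccc(O[Si](C(C)C)(C(C)C)C(C)C)cc1 | intermediate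
16 | caraganin C, 4-{(E)-2-[(2R,3R,4R)-2-(2,4-dimethoxyphenyl)-3-(4-hydroxybenzyl)-7-methoxychroman-4-yl]ethenyl}phenol | COc1ccc2c(c1)O[C@@H](c1ccc(OC)cc1OC)[C@H](Cc1ccc(O)cc1)[C@H]2/C=C/c1ccc(O)cc1 | target

Total step count: 8. Longest linear sequence: 6 steps (steps 1, 2, 4, 6, 7, 8).

**Steps most likely to fail**

Step 7. The chiral anion may discriminate poorly between the two enantiotopic arm/face pairings, or a racemic background path through an ion not bound to the chiral anion may compete. Fallback, from 12 back to 15: the ring is closed under substrate control only, with TMSOTf (20 mol %), 2,6-di-tert-butyl-4-methylpyridine and Et3SiH in CH2Cl2 at −78 °C (Lewis-acid Prins cyclisation of a mixed acetal followed by ionic hydrogenation of the benzylic cation). The same half-chair should give the all-trans product as the racemate, that is 15 together with its (2S,3S,4S) enantiomer F1. The enantiomers are separated by preparative HPLC on amylose tris(3,5-dimethylphenylcarbamate), and 15 goes on to step 8.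

Step 4. The second alkenyl Grignard may add to the vinylogous o-quinone methide 7 at the remote styryl carbon (1,6-addition), or 7 may close electrocyclically to a 2H-chromene before it is trapped. Fallback, from 2 back to 8, in which both arms are made by olefination and no o-quinone methide is involved: commercially available 2-bromo-5-methoxyphenol is protected with MOMCl and i-Pr2NEt to give 1-bromo-4-methoxy-2-(methoxymethoxy)benzene F2. Arylation of diethyl malonate catalysed by Pd(OAc)2/P(t-Bu)3 (K3PO4, toluene, 70 °C) gives diethyl 2-[4-methoxy-2-(methoxymethoxy)phenyl]propanedioate F3, and LiAlH4 (THF, 0 °C) reduces it to 2-[4-methoxy-2-(methoxymethoxy)phenyl]propane-1,3-diol F4. A double Mitsunobu reaction with 1-phenyl-1H-tetrazole-5-thiol (PPh3, DIAD) gives the bis(tetrazolyl sulfide) F5, which (NH4)6Mo7O24/H2O2 oxidises to the bis-sulfone F6. Double Julia-Kocienski olefination of F6 with aldehyde 2 (KHMDS, DME, −60 °C to rt) gives the (E,E)-diene MOM ether F7, and ZnBr2/n-PrSH (CH2Cl2, 0 °C) removes the MOM group to give 8.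

Step 6. The chloro ether 11 or the acetal 12 may ionise too early (uncatalysed racemic ring closure, hydrolysis on the adsorbent), or the electron-rich phenol may be alkylated on carbon. Fallback, from 8 back to 15: phenol 8 is acylated with commercially available 2,4-dimethoxybenzoyl chloride (Et3N, DMAP, CH2Cl2) to give the aryl 2,4-dimethoxybenzoate F8. Reductive acetylation (DIBAL-H, CH2Cl2, −78 °C; then Ac2O, pyridine, DMAP, −78 to 0 °C) gives the α-acetoxy ether F9, a more robust oxocarbenium precursor made under basic conditions. Under the conditions of step 7, F9 loses acetate to give the same ion 13 and hence 15.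

**Further compounds**
F1 | step 7 | (2S,3S,4S)-enantiomer of 15 | COc1ccc2c(c1)O[C@H](c1ccc(OC)cc1OC)[C@@H](Cc1ccc(O[Si](C(C)C)(C(C)C)C(C)C)cc1)[C@@H]2/C=C/c1ccc(O[Si](C(C)C)(C(C)C)C(C)C)cc1
F2 | step 4 | 1-bromo-4-methoxy-2-(methoxymethoxy)benzene | COCOc1cc(OC)ccc1Br
F3 | step 4 | diethyl 2-[4-methoxy-2-(methoxymethoxy)phenyl]propanedioate | CCOC(=O)C(C(=O)OCC)c1ccc(OC)cc1OCOC
F4 | step 4 | 2-[4-methoxy-2-(methoxymethoxy)phenyl]propane-1,3-diol | OCC(CO)c1ccc(OC)cc1OCOC
F5 | step 4 | 5,5'-{2-[4-methoxy-2-(methoxymethoxy)phenyl]propane-1,3-diylbis(sulfanediyl)}bis(1-phenyl-1H-tetrazole) | COCOc1cc(OC)ccc1C(CSc1nnnn1-c1ccccc1)CSc1nnnn1-c1ccccc1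
F6 | step 4 | 5,5'-{2-[4-methoxy-2-(methoxymethoxy)phenyl]propane-1,3-diyldisulfonyl}bis(1-phenyl-1H-tetrazole) | COCOc1cc(OC)ccc1C(CS(=O)(=O)c1nnnn1-c1ccccc1)CS(=O)(=O)c1nnnn1-c1ccccc1
F7 | step 4 | methoxymethyl ether of 8 | COCOc1cc(OC)ccc1C(/C=C/c1ccc(O[Si](C(C)C)(C(C)C)C(C)C)cc1)/C=C/c1ccc(O[Si](C(C)C)(C(C)C)C(C)C)cc1
F8 | step 6 | 2-{(1E,4E)-1,5-bis[4-(triisopropylsilyloxy)phenyl]penta-1,4-dien-3-yl}-5-methoxyphenyl 2,4-dimethoxybenzoate | COc1ccc(C(/C=C/c2ccc(O[Si](C(C)C)(C(C)C)C(C)C)cc2)/C=C/c2ccc(O[Si](C(C)C)(C(C)C)C(C)C)cc2)c(OC(=O)c2ccc(OC)cc2OC)c1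
F9 | step 6 | α-acetoxy ether, {2-[(1E,4E)-1,5-bis(4-triisopropylsilyloxyphenyl)penta-1,4-dien-3-yl]-5-methoxyphenoxy}(2,4-dimethoxyphenyl)methyl acetate (racemic) | COc1ccc(C(/C=C/c2ccc(O[Si](C(C)C)(C(C)C)C(C)C)cc2)/C=C/c2ccc(O[Si](C(C)C)(C(C)C)C(C)C)cc2)c(OC(OC(C)=O)c2ccc(OC)cc2OC)c1
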